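**Plan**

- Retrosynthesis: cut the C-6 ester into bicyclic alcohol 16 and hydroxy acid 25, take out the C-7=C-8 double bond, and add a CO2Me helper at C-3. Ring positions follow naphthalen-2-one numbering: C-2 ketone, C-3 carbinol, C-4 CH2, C-4a quaternary, C-5 CHMe, C-6 ester carbinol.
- Ring B is then cut at C-4–C-4a and C-2–C-3 in one [4+2] step: vinylketene silyl acetal 10 (ring A plus C-8a, C-1, C-2) and methyl 2-acetoxyacrylate 11 (C-3 with its oxygen, C-4).
- Enabling feature: ring B is a cyclohex-2-enone whose carbonyl C-2 and quaternary C-4a are the 1,4-termini of a C-2/C-1/C-8a/C-4a ester dienolate, and its C-1=C-8a double bond lies where a cycloaddition leaves it.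
- Forward order: ring A from 2,3-dimethylcyclohexenone, ring B by the cycloaddition, then C-7=C-8, then the side chain is joined last.
- Stereochemistry: C-6 from a Corey–Bakshi–Shibata reduction; C-5 by hydride delivery anti to the C-6 silyloxy group; C-4a from the C-5 methyl in the cycloaddition; C-3 by equilibration to the equatorial epimer; the side-chain carbinol from (S)-2-hydroxy-2-methylbutanoic acid.

Key step: step 7

Remark: compounds 1, 8, 11, 17 and 21 are taken as catalogue chemicals (11 is otherwise one step from methyl pyruvate and acetic anhydride).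

**Route**

Step 1
Reactants: 1 2,3-dimethylcyclohex-2-en-1-one
Product: 2 (1S)-2,3-dimethylcyclohex-2-en-1-ol
Conditions: (R)-1-methyl-3,3-diphenyltetrahydro-1H,3H-pyrrolo[1,2-c][1,3,2]oxazaborole (10 mol %), BH3·SMe2, THF, −20 °C; MeOH
Reagents that add atoms: none
Why: Corey–Bakshi–Shibata reduction, in which the fully substituted alkenyl side acts as the large group, so the (R)-catalyst should deliver hydride to give the (S)-allylic alcohol, as is general for 2-substituted cyclohexenones.

Step 2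
Reactants: 2 (1S)-2,3-dimethylcyclohex-2-en-1-ol
Product: 3 tert-butyl{[(1S)-2,3-dimethylcyclohex-2-en-1-yl]oxy}dimethylsilane
Conditions: TBSCl, imidazole, DMF, rt
Reagents that add atoms: tert-butyldimethylsilyl chloride, CC(C)(C)[Si](C)(C)Cl
Why: Standard silylation of a secondary alcohol; the bulky silyl ether later shields its own carbinol C–H and directs the conjugate reduction.

Step 3
Reactants: 3 tert-butyl{[(1S)-2,3-dimethylcyclohex-2-en-1-yl]oxy}dimethylsilane
Product: 4 (4S)-4-[(tert-butyldimethylsilyl)oxy]-2,3-dimethylcyclohex-2-en-1-one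
Conditions: Rh2(cap)4 [dirhodium tetrakis(caprolactamate)] (1 mol %), t-BuOOH (70% aq, 5 equiv), K2CO3, CH2Cl2, rt
Reagents that add atoms: tert-butyl hydroperoxide, CC(C)(C)OO
Why: Radical allylic oxidation (hydrogen abstraction by the tert-butylperoxyl radical, collapse of the mixed peroxide) should take the ring CH2 in preference to the methyl groups and the shielded carbinol C–H, giving the γ-silyloxy enone without touching the stereocentre.

Step 4
Reactants: 4 (4S)-4-[(tert-butyldimethylsilyl)oxy]-2,3-dimethylcyclohex-2-en-1-one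
Product: 7 (3R,4S)-4-[(tert-butyldimethylsilyl)oxy]-2,3-dimethylcyclohex-1-en-1-yl trifluoromethanesulfonate, via silyl enol ether 5 (not isolated), via lithium enolate 6 (not isolated)
Conditions: [(Ph3P)CuH]6 (3 mol %), PhMe2SiH, toluene, rt; MeLi, THF, 0 °C; N-(5-chloropyridin-2-yl)-N-(trifluoromethylsulfonyl)trifluoromethanesulfonamide, −78 °C to rt
Reagents that add atoms: N-(5-chloropyridin-2-yl)-N-(trifluoromethylsulfonyl)trifluoromethanesulfonamide, FC(F)(F)S(=O)(=O)N(c1ccc(Cl)cn1)S(=O)(=O)C(F)(F)F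
Why: Copper hydride 1,4-hydrosilylation should deliver hydride to the β-carbon anti to the pseudoaxial silyloxy group, which sets the methyl-bearing centre (R, methyl cis to the silyloxy group) and gives the tetrasubstituted enol ether regiospecifically, and silicon–lithium exchange followed by O-triflation fixes that regiochemistry in the enol triflate.

Step 5
Reactants: 7 (3R,4S)-4-[(tert-butyldimethylsilyl)oxy]-2,3-dimethylcyclohex-1-en-1-yl trifluoromethanesulfonate; 8 (2-ethoxy-2-oxoethyl)zinc bromide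
Product: 9 ethyl 2-[(3R,4S)-4-[(tert-butyldimethylsilyl)oxy]-2,3-dimethylcyclohex-1-en-1-yl]acetate
Conditions: Pd(PPh3)4 (5 mol %), THF, 60 °C
Reagents that add atoms: none
Why: Negishi cross-coupling of an alkenyl triflate with a Reformatsky-type zinc ester enolate (oxidative addition to zerovalent palladium, transmetalation, reductive elimination) should give the β,γ-unsaturated ester without moving the double bond.

Step 6
Reactants: 9 ethyl 2-[(3R,4S)-4-[(tert-butyldimethylsilyl)oxy]-2,3-dimethylcyclohex-1-en-1-yl]acetate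
Product: 10 tert-butyl{[(1S,2R)-4-[2-ethoxy-2-(trimethylsilyloxy)ethenyl]-2,3-dimethylcyclohex-3-en-1-yl]oxy}dimethylsilane
Conditions: Me3SiCl, then LiN(iPr)2 (in situ quench), THF, −78 °C to rt; pentane, filtration under argon
Reagents that add atoms: chlorotrimethylsilane, C[Si](C)(C)Cl
Why: Deprotonation of the doubly activated α-CH2 gives the ester dienolate, which is O-silylated by the chlorosilane already present to the vinylketene silyl acetal; no stereocentre is touched.

Step 7
Reactants: 10 tert-butyl{[(1S,2R)-4-[2-ethoxy-2-(trimethylsilyloxy)ethenyl]-2,3-dimethylcyclohex-3-en-1-yl]oxy}dimethylsilane; 11 methyl 2-acetoxyacrylate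
Product: 13 methyl (4aR,5R,6S)-3-acetoxy-6-[(tert-butyldimethylsilyl)oxy]-4a,5-dimethyl-2-oxo-2,3,4,4a,5,6,7,8-octahydronaphthalene-3-carboxylate, via mixed ketal cycloadduct 12 (not isolated)
Conditions: toluene, 2,6-di-tert-butyl-4-methylphenol (cat.), sealed tube, 110 °C; then 1 M HCl, THF, 0 °C
Reagents that add atoms: none
Why: Thermal Diels–Alder reaction of a 1-alkoxy-1-silyloxy-diene with a captodative acrylate, the known way from a β,γ-unsaturated ester to a cyclohexenone: the diene C(OEt)(OSiMe3)=CH–C(ring)=C(Me) adds across CH2=C(OAc)CO2Me, most likely asynchronously with the C-4–C-4a bond (ring terminus to acrylate CH2) leading. Ring B closes by an intermolecular [4+2] cycloaddition in which the second bond, C-2–C-3, forms between the acetal carbon and the acetoxy-bearing carbon (in the stepwise limit a 6-exo-trig attack of the ester enolate on the O-silyl oxocarbenium ion), and hydrolysis of mixed ketal 12 then gives the C-2 ketone conjugated with the new C-1=C-8a double bond. The quaternary centre C-4a is set by the resident C-5 methyl: allylic 1,2-strain with the C-4a methyl holds it pseudoaxial, so the dienophile should add to the opposite face and the two methyl groups end up cis. C-3 is formed as a mixture here and is corrected in step 9, where it can equilibrate once the ester is gone. The step needs regioselectivity (CH2 to C-4a, oxygenated carbon to C-2), which the polarity of the partners secures (ketene acetal nucleophilic at its γ-terminus, acrylate electrophilic at CH2), and γ- over α-attack, which ring closure secures because only the γ-adduct can form the six-membered ring.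

Step 8
Reactants: 13 methyl (4aR,5R,6S)-3-acetoxy-6-[(tert-butyldimethylsilyl)oxy]-4a,5-dimethyl-2-oxo-2,3,4,4a,5,6,7,8-octahydronaphthalene-3-carboxylate
Product: 14 methyl (4aR,5R,6S)-3-acetoxy-6-[(tert-butyldimethylsilyl)oxy]-4a,5-dimethyl-2-oxo-2,3,4,4a,5,6-hexahydronaphthalene-3-carboxylate
Conditions: chloranil, t-BuOH, reflux
Reagents that add atoms: none
Why: Chloranil dehydrogenation of an enone to the linear dienone (γ-enolisation, hydride abstraction from C-7, proton loss) can only go toward C-7/C-8 because C-3 is quaternary at this stage; no stereocentre is affected.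

Step 9
Reactants: 14 methyl (4aR,5R,6S)-3-acetoxy-6-[(tert-butyldimethylsilyl)oxy]-4a,5-dimethyl-2-oxo-2,3,4,4a,5,6-hexahydronaphthalene-3-carboxylate
Product: 15 (3R,4aR,5R,6S)-6-[(tert-butyldimethylsilyl)oxy]-4a,5-dimethyl-2-oxo-2,3,4,4a,5,6-hexahydronaphthalen-3-yl acetate
Conditions: LiCl, H2O (2 equiv), DMSO, 120 °C
Reagents that add atoms: none
Why: Krapcho dealkoxycarbonylation (chloride attack on the methyl ester, loss of CO2) leaves an enolate that is protonated at C-3, and under the warm, weakly basic conditions the α-acetoxy ketone should settle as the equatorial (3R) epimer trans to the axial angular methyl, which avoids a 1,3-diaxial contact.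

Step 10
Reactants: 15 (3R,4aR,5R,6S)-6-[(tert-butyldimethylsilyl)oxy]-4a,5-dimethyl-2-oxo-2,3,4,4a,5,6-hexahydronaphthalen-3-yl acetate
Product: 16 (3R,4aR,5R,6S)-6-hydroxy-4a,5-dimethyl-2-oxo-2,3,4,4a,5,6-hexahydronaphthalen-3-yl acetate
Conditions: HF·pyridine, pyridine, THF, 0 °C to rt
Reagents that add atoms: none
Why: Buffered fluoride cleavage of the secondary silyl ether should leave the acetate, the dienone and the epimerisable C-3 untouched.

Step 11
Reactants: 17 (2S)-2-hydroxy-2-methylbutanoic acid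
Product: 18 methyl (2S)-2-hydroxy-2-methylbutanoate
Conditions: MeI, K2CO3, DMF, rt
Reagents that add atoms: iodomethane, CI
Why: O-alkylation of the carboxylate; the tertiary alcohol does not react and the stereocentre is not involved.

Step 12
Reactants: 18 methyl (2S)-2-hydroxy-2-methylbutanoate
Product: 19 methyl (2S)-2-methyl-2-[(triethylsilyl)oxy]butanoate
Conditions: Et3SiOTf, 2,6-lutidine, CH2Cl2, 0 °C
Reagents that add atoms: triethylsilyl trifluoromethanesulfonate, CC[Si](CC)(CC)OS(=O)(=O)C(F)(F)F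
Why: A silyl triflate with a hindered base silylates the tertiary alcohol, which protects the α-hydroxy aldehyde to come against acyloin-type rearrangement.

Step 13
Reactants: 19 methyl (2S)-2-methyl-2-[(triethylsilyl)oxy]butanoate
Product: 20 (2S)-2-methyl-2-[(triethylsilyl)oxy]butanal
Conditions: iBu2AlH, CH2Cl2, −78 °C; aqueous potassium sodium tartrate
Reagents that add atoms: none
Why: Low-temperature hydride reduction stops at the aluminium hemiacetal, stabilised by the α-silyloxy group, and gives the aldehyde on work-up; the quaternary stereocentre cannot epimerise.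

Step 14
Reactants: 20 (2S)-2-methyl-2-[(triethylsilyl)oxy]butanal; 21 triethyl 4-phosphonocrotonate
Product: 23 ethyl (2E,4E,6S)-6-methyl-6-[(triethylsilyl)oxy]octa-2,4-dienoate, via lithiated phosphonate 22 (not isolated)
Conditions: LiN(SiMe3)2, THF, −78 °C; then 20, −78 to 0 °C
Reagents that add atoms: none
Why: Vinylogous Horner–Wadsworth–Emmons olefination, in which the stabilised anion reacts at the carbon next to phosphorus and reversible addition should give the (4E) alkene while the (2E) geometry of the reagent is kept.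

Step 15
Reactants: 23 ethyl (2E,4E,6S)-6-methyl-6-[(triethylsilyl)oxy]octa-2,4-dienoate
Product: 25 (2E,4E,6S)-6-hydroxy-6-methylocta-2,4-dienoic acid, via lithium carboxylate 24 (not isolated)
Conditions: LiOH, THF/MeOH/H2O, rt; then 1 M HCl to pH 2, rt
Reagents that add atoms: lithium hydroxide, [Li+].[OH-]
Why: Saponification of the ethyl ester followed by acid cleavage of the silyl ether in the same flask; the (E,E)-diene geometry prevents lactonisation.

Step 16
Reactants: 25 (2E,4E,6S)-6-hydroxy-6-methylocta-2,4-dienoic acid; 16 (3R,4aR,5R,6S)-6-hydroxy-4a,5-dimethyl-2-oxo-2,3,4,4a,5,6-hexahydronaphthalen-3-yl acetate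
Product: 27 (3R,4aR,5R,6S)-3-acetoxy-4a,5-dimethyl-2-oxo-2,3,4,4a,5,6-hexahydronaphthalen-6-yl (2E,4E,6S)-6-hydroxy-6-methylocta-2,4-dienoate, via mixed anhydride 26 (not isolated)
Conditions: 2,4,6-trichlorobenzoyl chloride, Et3N, THF, rt; then 16, 4-(dimethylamino)pyridine, toluene, rt to 40 °C
Reagents that add atoms: none
Why: Yamaguchi esterification, in which the acylpyridinium formed from the mixed anhydride acylates the secondary alcohol with retention at C-6, while the tertiary alcohol of the acid is too hindered to compete.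

Step 17
Reactants: 27 (3R,4aR,5R,6S)-3-acetoxy-4a,5-dimethyl-2-oxo-2,3,4,4a,5,6-hexahydronaphthalen-6-yl (2E,4E,6S)-6-hydroxy-6-methylocta-2,4-dienoate
Product: 28 (3R,4aR,5R,6S)-3-hydroxy-4a,5-dimethyl-2-oxo-2,3,4,4a,5,6-hexahydronaphthalen-6-yl (2E,4E,6S)-6-hydroxy-6-methylocta-2,4-dienoate
Conditions: K2CO3 (0.2 equiv), MeOH, 0 °C, argon
Reagents that add atoms: none
Why: Mild base-catalysed methanolysis should remove the activated α-keto acetate much faster than the hindered, conjugated dienoate, and C-3 stays in its more stable equatorial (R) configuration.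

**Compound list**

1 | 2,3-dimethylcyclohex-2-en-1-one | CC1=C(C)C(=O)CCC1 | starting material
2 | (1S)-2,3-dimethylcyclohex-2-en-1-ol | O[C@H]1CCCC(C)=C1C | intermediate
3 | tert-butyl{[(1S)-2,3-dimethylcyclohex-2-en-1-yl]oxy}dimethylsilane | CC(C)(C)[Si](C)(C)O[C@H]1CCCC(C)=C1C | intermediate
4 | (4S)-4-[(tert-butyldimethylsilyl)oxy]-2,3-dimethylcyclohex-2-en-1-one | CC(C)(C)[Si](C)(C)O[C@H]1CCC(=O)C(C)=C1C | intermediate
5 | tert-butyl{[(1S,2R)-4-{[dimethyl(phenyl)silyl]oxy}-2,3-dimethylcyclohex-3-en-1-yl]oxy}dimethylsilane | CC(C)(C)[Si](C)(C)O[C@H]1CCC(O[Si](C)(C)c2ccccc2)=C(C)[C@H]1C | intermediate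
6 | lithium (3R,4S)-4-[(tert-butyldimethylsilyl)oxy]-2,3-dimethylcyclohex-1-en-1-olate | CC(C)(C)[Si](C)(C)O[C@H]1CCC(O[Li])=C(C)[C@H]1C | intermediate
7 | (3R,4S)-4-[(tert-butyldimethylsilyl)oxy]-2,3-dimethylcyclohex-1-en-1-yl trifluoromethanesulfonate | CC(C)(C)[Si](C)(C)O[C@H]1CCC(OS(=O)(=O)C(F)(F)F)=C(C)[C@H]1C | intermediate
8 | (2-ethoxy-2-oxoethyl)zinc bromide | CCOC(=O)C[Zn]Br | starting material
9 | ethyl 2-[(3R,4S)-4-[(tert-butyldimethylsilyl)oxy]-2,3-dimethylcyclohex-1-en-1-yl]acetate | CC(C)(C)[Si](C)(C)O[C@H]1CCC(CC(=O)OCC)=C(C)[C@H]1C | intermediate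
10 | tert-butyl{[(1S,2R)-4-[2-ethoxy-2-(trimethylsilyloxy)ethenyl]-2,3-dimethylcyclohex-3-en-1-yl]oxy}dimethylsilane (ketene acetal geometry not defined) | CC(C)(C)[Si](C)(C)O[C@H]1CCC(C=C(OCC)O[Si](C)(C)C)=C(C)[C@H]1C | intermediate
11 | methyl 2-acetoxyacrylate | COC(=O)C(=C)OC(C)=O | starting material
12 | methyl (4aR,5R,6S)-3-acetoxy-6-[(tert-butyldimethylsilyl)oxy]-2-ethoxy-4a,5-dimethyl-2-(trimethylsilyloxy)-2,3,4,4a,5,6,7,8-octahydronaphthalene-3-carboxylate (epimers at C-2 and C-3) | CC(C)(C)[Si](C)(C)O[C@H]1CCC2=CC(OCC)(O[Si](C)(C)C)C(OC(C)=O)(C(=O)OC)C[C@]2(C)[C@H]1C | intermediate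
13 | methyl (4aR,5R,6S)-3-acetoxy-6-[(tert-butyldimethylsilyl)oxy]-4a,5-dimethyl-2-oxo-2,3,4,4a,5,6,7,8-octahydronaphthalene-3-carboxylate (C-3 epimers) | CC(C)(C)[Si](C)(C)O[C@H]1CCC2=CC(=O)C(OC(C)=O)(C(=O)OC)C[C@]2(C)[C@H]1C | intermediate
14 | methyl (4aR,5R,6S)-3-acetoxy-6-[(tert-butyldimethylsilyl)oxy]-4a,5-dimethyl-2-oxo-2,3,4,4a,5,6-hexahydronaphthalene-3-carboxylate (C-3 epimers) | CC(C)(C)[Si](C)(C)O[C@H]1C=CC2=CC(=O)C(OC(C)=O)(C(=O)OC)C[C@]2(C)[C@H]1C | intermediate
15 | (3R,4aR,5R,6S)-6-[(tert-butyldimethylsilyl)oxy]-4a,5-dimethyl-2-oxo-2,3,4,4a,5,6-hexahydronaphthalen-3-yl acetate | CC(C)(C)[Si](C)(C)O[C@H]1C=CC2=CC(=O)[C@H](OC(C)=O)C[C@]2(C)[C@H]1C | intermediate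
16 | (3R,4aR,5R,6S)-6-hydroxy-4a,5-dimethyl-2-oxo-2,3,4,4a,5,6-hexahydronaphthalen-3-yl acetate | O[C@H]1C=CC2=CC(=O)[C@H](OC(C)=O)C[C@]2(C)[C@H]1C | intermediate
17 | (2S)-2-hydroxy-2-methylbutanoic acid | CC[C@](C)(O)C(=O)O | starting material
18 | methyl (2S)-2-hydroxy-2-methylbutanoate | CC[C@](C)(O)C(=O)OC | intermediate
19 | methyl (2S)-2-methyl-2-[(triethylsilyl)oxy]butanoate | CC[C@](C)(O[Si](CC)(CC)CC)C(=O)OC | intermediate
20 | (2S)-2-methyl-2-[(triethylsilyl)oxy]butanal | CC[C@](C)(O[Si](CC)(CC)CC)C=O | intermediate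
21 | triethyl 4-phosphonocrotonate [ethyl (2E)-4-(diethoxyphosphoryl)but-2-enoate] | CCOC(=O)/C=C/CP(=O)(OCC)OCC | starting material
22 | lithium salt of ethyl (2E)-4-(diethoxyphosphoryl)but-2-enoate (carbanion next to phosphorus) | [Li+].CCOC(=O)/C=C/[CH-]P(=O)(OCC)OCC | intermediate
23 | ethyl (2E,4E,6S)-6-methyl-6-[(triethylsilyl)oxy]octa-2,4-dienoate | CC[C@](C)(O[Si](CC)(CC)CC)/C=C/C=C/C(=O)OCC | intermediate
24 | lithium (2E,4E,6S)-6-methyl-6-[(triethylsilyl)oxy]octa-2,4-dienoate | [Li+].CC[C@](C)(O[Si](CC)(CC)CC)/C=C/C=C/C([O-])=O | intermediate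
25 | (2E,4E,6S)-6-hydroxy-6-methylocta-2,4-dienoic acid | CC[C@](C)(O)/C=C/C=C/C(=O)O | intermediate
26 | (2E,4E,6S)-6-hydroxy-6-methylocta-2,4-dienoic 2,4,6-trichlorobenzoic anhydride | CC[C@](C)(O)/C=C/C=C/C(=O)OC(=O)c1c(Cl)cc(Cl)cc1Cl | intermediate
27 | (3R,4aR,5R,6S)-3-acetoxy-4a,5-dimethyl-2-oxo-2,3,4,4a,5,6-hexahydronaphthalen-6-yl (2E,4E,6S)-6-hydroxy-6-methylocta-2,4-dienoate | CC[C@](C)(O)/C=C/C=C/C(=O)O[C@H]1C=CC2=CC(=O)[C@H](OC(C)=O)C[C@]2(C)[C@H]1C | intermediate
28 | (3R,4aR,5R,6S)-3-hydroxy-4a,5-dimethyl-2-oxo-2,3,4,4a,5,6-hexahydronaphthalen-6-yl (2E,4E,6S)-6-hydroxy-6-methylocta-2,4-dienoate | CC[C@](C)(O)/C=C/C=C/C(=O)O[C@H]1C=CC2=CC(=O)[C@H](O)C[C@]2(C)[C@H]1C | target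

**Step count and risks**

Total steps: 17. Longest linear sequence: 12 (steps 1–10, 16, 17).

Step 7. The cycloaddition may stall because the reactive s-cis conformer places the C-4a methyl and an oxygen substituent inside the diene; the ketene acetal may instead add in an open-chain Michael sense through its α-carbon or be lost by desilylation. The fallback builds ring B by Robinson annulation and adds the C-3 oxygen afterwards. It sets out from silyl enol ether 5, isolated after the reduction stage of step 4. MeLi would give enolate 6, which should add to 3-(trimethylsilyl)but-3-en-2-one anti to the neighbouring methyl to give (2R,3R,4S)-4-[(tert-butyldimethylsilyl)oxy]-2,3-dimethyl-2-[3-oxo-2-(trimethylsilyl)butyl]cyclohexan-1-one F1. KOH in MeOH should desilylate it and close it by aldol condensation to (4aR,5R,6S)-6-[(tert-butyldimethylsilyl)oxy]-4a,5-dimethyl-4,4a,5,6,7,8-hexahydronaphthalen-2(3H)-one F2. LiN(iPr)2 and Me3SiCl should give the cross-conjugated dienol ether tert-butyldimethyl{[(1R,2S,8aR)-1,8a-dimethyl-6-(trimethylsilyloxy)-1,2,3,4,8,8a-hexahydronaphthalen-2-yl]oxy}silane F3. Rubottom oxidation with mCPBA, anti to the angular methyl, and dilute acid should give (3R,4aR,5R,6S)-6-[(tert-butyldimethylsilyl)oxy]-3-hydroxy-4a,5-dimethyl-4,4a,5,6,7,8-hexahydronaphthalen-2(3H)-one F4. Ac2O in pyridine should give (3R,4aR,5R,6S)-6-[(tert-butyldimethylsilyl)oxy]-4a,5-dimethyl-2-oxo-2,3,4,4a,5,6,7,8-octahydronaphthalen-3-yl acetate F5, and chloranil in refluxing t-BuOH would bring the route back at dienone acetate 15.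

Step 4. Hydride transfer to the fully substituted β-carbon may be slow, so that 1,2-reduction or incomplete conversion results, and facial selectivity may be lower than for cuprate additions. The fallback reaches the same enolate by hydrogenation and thermodynamic enolisation. It sets out from enone 4. H2 over Pd/C in EtOAc should add hydrogen anti to the silyloxy group to give (3R,4S)-4-[(tert-butyldimethylsilyl)oxy]-2,3-dimethylcyclohexan-1-one F6 (C-2 epimers, of no consequence). Me3SiI with hexamethyldisilazane should give the more substituted enol ether tert-butyl{[(1S,2R)-2,3-dimethyl-4-(trimethylsilyloxy)cyclohex-3-en-1-yl]oxy}dimethylsilane F7. MeLi would then give lithium enolate 6, where the route is rejoined.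

Step 3. Hydrogen abstraction may also occur at the silyloxy-bearing allylic carbon, which would erase the stereocentre and return enone 1. The fallback deactivates that C–H bond with an acyl group. It sets out from alcohol 2. Ac2O in pyridine should give (1S)-2,3-dimethylcyclohex-2-en-1-yl acetate F8. CrO3·3,5-dimethylpyrazole in CH2Cl2 at −20 °C should oxidise the ring CH2 to (1S)-2,3-dimethyl-4-oxocyclohex-2-en-1-yl acetate F9. Brief K2CO3/MeOH at 0 °C should give (4S)-4-hydroxy-2,3-dimethylcyclohex-2-en-1-one F10, and TBSCl with imidazole would bring the route back at enone 4.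

Further compounds
F1 | step 7 | (2R,3R,4S)-4-[(tert-butyldimethylsilyl)oxy]-2,3-dimethyl-2-[3-oxo-2-(trimethylsilyl)butyl]cyclohexan-1-one | CC(C)(C)[Si](C)(C)O[C@H]1CCC(=O)[C@](C)(CC(C(C)=O)[Si](C)(C)C)[C@H]1C
F2 | step 7 | (4aR,5R,6S)-6-[(tert-butyldimethylsilyl)oxy]-4a,5-dimethyl-4,4a,5,6,7,8-hexahydronaphthalen-2(3H)-one | CC(C)(C)[Si](C)(C)O[C@H]1CCC2=CC(=O)CC[C@]2(C)[C@H]1C
F3 | step 7 | tert-butyldimethyl{[(1R,2S,8aR)-1,8a-dimethyl-6-(trimethylsilyloxy)-1,2,3,4,8,8a-hexahydronaphthalen-2-yl]oxy}silane | CC(C)(C)[Si](C)(C)O[C@H]1CCC2=CC(O[Si](C)(C)C)=CC[C@]2(C)[C@H]1C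
F4 | step 7 | (3R,4aR,5R,6S)-6-[(tert-butyldimethylsilyl)oxy]-3-hydroxy-4a,5-dimethyl-4,4a,5,6,7,8-hexahydronaphthalen-2(3H)-one | CC(C)(C)[Si](C)(C)O[C@H]1CCC2=CC(=O)[C@H](O)C[C@]2(C)[C@H]1C
F5 | step 7 | (3R,4aR,5R,6S)-6-[(tert-butyldimethylsilyl)oxy]-4a,5-dimethyl-2-oxo-2,3,4,4a,5,6,7,8-octahydronaphthalen-3-yl acetate | CC(C)(C)[Si](C)(C)O[C@H]1CCC2=CC(=O)[C@H](OC(C)=O)C[C@]2(C)[C@H]1C
F6 | step 4 | (3R,4S)-4-[(tert-butyldimethylsilyl)oxy]-2,3-dimethylcyclohexan-1-one | CC(C)(C)[Si](C)(C)O[C@H]1CCC(=O)C(C)[C@H]1C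
F7 | step 4 | tert-butyl{[(1S,2R)-2,3-dimethyl-4-(trimethylsilyloxy)cyclohex-3-en-1-yl]oxy}dimethylsilane | CC(C)(C)[Si](C)(C)O[C@H]1CCC(O[Si](C)(C)C)=C(C)[C@H]1C
F8 | step 3 | (1S)-2,3-dimethylcyclohex-2-en-1-yl acetate | CC(=O)O[C@H]1CCCC(C)=C1C
F9 | step 3 | (1S)-2,3-dimethyl-4-oxocyclohex-2-en-1-yl acetate | CC(=O)O[C@H]1CCC(=O)C(C)=C1C
F10 | step 3 | (4S)-4-hydroxy-2,3-dimethylcyclohex-2-en-1-one | O[C@H]1CCC(=O)C(C)=C1C
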